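**Retrosyn­thetic overview**
- Last operation: global desilylation of a tetra-O-silyl flavanone. Rings A and B are bought as aromatic rings (phloroglucinol, 2,4-dihydroxybenzaldehyde); ring C is formed last.
- Ring C is cut at C3–C4 and O1–C2, giving a ring-A salicylaldehyde and a ring-B arylacetylene. They are joined by Rh-catalysed alkyne hydroacylation relayed into an enantioselective oxa-Michael closure.
- Enabling feature: the salicyl motif of ring A, i.e. the free phenolic oxygen (future O1, on C8a) ortho to the formyl carbon (future C4, on C4a). It chelates Rh for C–H insertion and then closes onto C2. O5 and O7 are silylated, so only the 8-substituted flavanone can form.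
- Ring A: phloroglucinol is desymmetrised (two MOM groups as ortho-directors, TIPS on the future O5). The C8 side chain enters by aryllithium alkylation and the formyl group by Mg-mediated ortho-formylation.
- Side-chain stereocentre: taken from (R)-limonene by ring cleavage, ketone methylenation and one-carbon excision (Barton iododecarboxylation).

Key step: step 13

Remark: commercial (+)-limonene oxide is a cis/trans mixture at the epoxide; both isomers converge in step 1, only C4 (R) matters.
Remark: the quinidine-derived thiourea is assumed to give the 2S series; if the facial sense is opposite on this substrate, the quinine-derived pseudo-enantiomer is used under the same conditions.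

**Route**

Step 1
Reactants: 1 (4R)-limonene 1,2-oxide
Product: 3 (3R)-6-oxo-3-(prop-1-en-2-yl)heptanal, via diol 2 (not isolated)
Conditions: H5IO6, THF/H2O, 0 °C → rt
Reagents that add atoms: water, O
Why: Epoxide hydrolysis followed by periodate (Malaprade) glycol cleavage should open only the C1–C2 bond, leaving the isopropenyl group and the stereocentre untouched.

Step 2
Reactants: 3 (3R)-6-oxo-3-(prop-1-en-2-yl)heptanal
Product: 4 (3R)-6-oxo-3-(prop-1-en-2-yl)heptanoic acid
Conditions: NaClO2, NaH2PO4, 2-methylbut-2-ene, t-BuOH/H2O, rt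
Reagents that add atoms: sodium chlorite, [Na+].[O-]Cl=O
Why: Pinnick oxidation is selective for the aldehyde over the ketone, and the scavenger protects the alkene from hypochlorite.

Step 3
Reactants: 4 (3R)-6-oxo-3-(prop-1-en-2-yl)heptanoic acid
Product: 5 (3R)-6-methyl-3-(prop-1-en-2-yl)hept-6-enoic acid
Conditions: Ph3PCH3Br, KOt-Bu (3 equiv), THF, 0 °C → rt; then aq. HCl
Reagents that add atoms: methyltriphenylphosphonium bromide, C[P+](c1ccccc1)(c1ccccc1)c1ccccc1.[Br-]
Why: Wittig methylenation with excess ylide tolerates the carboxylate, and the stereocentre is not adjacent to any acidic position.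

Step 4
Reactants: 5 (3R)-6-methyl-3-(prop-1-en-2-yl)hept-6-enoic acid
Product: 7 (3S)-3-(iodomethyl)-2,6-dimethylhepta-1,6-diene, via Barton ester 6 (not isolated)
Conditions: 1-hydroxypyridine-2(1H)-thione, DCC, DMAP (cat.), CH2Cl2, dark; then CHI3, PhH, hν (W lamp)
Reagents that add atoms: iodoform, IC(I)I
Why: Barton decarboxylative iodination excises the extra carbon; iodine transfer from iodoform should outrun cyclisation of the primary radical onto the 1,1-disubstituted alkene, and the stereocentre (not the radical carbon) is retained (the descriptor changes to S by priority only).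

Step 5
Reactants: 8 phloroglucinol
Product: 9 3,5-bis(methoxymethoxy)phenol
Conditions: MOMCl (2.0 equiv), i-Pr2NEt, CH2Cl2, 0 °C → rt; chromatography
Reagents that add atoms: chloromethyl methyl ether, COCCl
Why: Statistical O-alkylation of a C3-symmetric triol, so only the degree of alkylation has to be separated.

Step 6
Reactants: 9 3,5-bis(methoxymethoxy)phenol
Product: 10 [3,5-bis(methoxymethoxy)phenoxy]tri(propan-2-yl)silane
Conditions: TIPSCl, imidazole, DMF, rt
Reagents that add atoms: chlorotri(propan-2-yl)silane, CC(C)[Si](Cl)(C(C)C)C(C)C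
Why: Standard phenol silylation puts a robust, non-directing group on the future O5.

Step 7
Reactants: 10 [3,5-bis(methoxymethoxy)phenoxy]tri(propan-2-yl)silane; 7 (3S)-3-(iodomethyl)-2,6-dimethylhepta-1,6-diene
Product: 12 {3,5-bis(methoxymethoxy)-4-[(2R)-5-methyl-2-(prop-1-en-2-yl)hex-5-en-1-yl]phenoxy}tri(propan-2-yl)silane, via aryllithium 11 (not isolated)
Conditions: n-BuLi, THF, 0 °C; then 7, CuI (10 mol %), DMPU, −20 °C → rt
Reagents that add atoms: none
Why: Directed ortho-metalation occurs between the two OMOM groups (the OTIPS group does not direct), and copper-assisted SN2 alkylation at the primary carbon leaves the adjacent stereocentre untouched (descriptor R by priority).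

Step 8
Reactants: 12 {3,5-bis(methoxymethoxy)-4-[(2R)-5-methyl-2-(prop-1-en-2-yl)hex-5-en-1-yl]phenoxy}tri(propan-2-yl)silane
Product: 13 2-[(2R)-5-methyl-2-(prop-1-en-2-yl)hex-5-en-1-yl]-5-{[tri(propan-2-yl)silyl]oxy}benzene-1,3-diol
Conditions: conc. HCl (cat.), MeOH, 40 °C
Reagents that add atoms: none
Why: Acetal methanolysis removes both MOM groups, while the aryl TIPS ether and, under dilute acid and short exposure, the 1,1-disubstituted alkenes should survive.

Step 9
Reactants: 13 2-[(2R)-5-methyl-2-(prop-1-en-2-yl)hex-5-en-1-yl]-5-{[tri(propan-2-yl)silyl]oxy}benzene-1,3-diol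
Product: 15 2,4-dihydroxy-3-[(2R)-5-methyl-2-(prop-1-en-2-yl)hex-5-en-1-yl]-6-{[tri(propan-2-yl)silyl]oxy}benzaldehyde, via benzylic alcohol 14 (not isolated)
Conditions: MgCl2, Et3N, (CH2O)n, MeCN, reflux
Reagents that add atoms: paraformaldehyde, C=O
Why: Casnati–Skattebøl ortho-formylation of the magnesium phenoxide; the two open ortho positions are equivalent by symmetry, so the formyl group can only end up next to a hydroxyl that is flanked on its other side by the side chain.

Step 10
Reactants: 15 2,4-dihydroxy-3-[(2R)-5-methyl-2-(prop-1-en-2-yl)hex-5-en-1-yl]-6-{[tri(propan-2-yl)silyl]oxy}benzaldehyde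
Product: 16 2-hydroxy-3-[(2R)-5-methyl-2-(prop-1-en-2-yl)hex-5-en-1-yl]-4,6-bis{[tri(propan-2-yl)silyl]oxy}benzaldehyde
Conditions: TIPSCl (1.1 equiv), imidazole, DMAP (cat.), DMF, rt
Reagents that add atoms: chlorotri(propan-2-yl)silane, CC(C)[Si](Cl)(C(C)C)C(C)C
Why: Selective silylation of the non-chelated 4-OH; the 2-OH is hydrogen-bonded to the formyl group and flanked on both sides, so it should stay free.

Step 11
Reactants: 17 2,4-dihydroxybenzaldehyde
Product: 18 2,4-bis{[tert-butyl(dimethyl)silyl]oxy}benzaldehyde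
Conditions: TBSCl (2.5 equiv), imidazole, DMF, rt
Reagents that add atoms: tert-butylchlorodimethylsilane, CC(C)(C)[Si](C)(C)Cl
Why: Standard exhaustive phenol silylation.

Step 12
Reactants: 18 2,4-bis{[tert-butyl(dimethyl)silyl]oxy}benzaldehyde
Product: 19 [(4-ethynyl-1,3-phenylene)bis(oxy)]bis[tert-butyl(dimethyl)silane]
Conditions: TMSCHN2, LDA, THF, −78 °C → rt
Reagents that add atoms: (trimethylsilyl)diazomethane, C[Si](C)(C)C=[N+]=[N-]
Why: Colvin homologation (Peterson-type elimination, then 1,2-hydrogen shift of the alkylidene carbene) gives the terminal alkyne without the methanolic base that would cleave aryl silyl ethers.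

Step 13
Reactants: 16 2-hydroxy-3-[(2R)-5-methyl-2-(prop-1-en-2-yl)hex-5-en-1-yl]-4,6-bis{[tri(propan-2-yl)silyl]oxy}benzaldehyde; 19 [(4-ethynyl-1,3-phenylene)bis(oxy)]bis[tert-butyl(dimethyl)silane]
Product: 21 (2S)-2-(2,4-bis{[tert-butyl(dimethyl)silyl]oxy}phenyl)-8-[(2R)-5-methyl-2-(prop-1-en-2-yl)hex-5-en-1-yl]-5,7-bis{[tri(propan-2-yl)silyl]oxy}-2,3-dihydro-4H-chromen-4-one, via chalcone 20 (not isolated)
Conditions: [Rh(cod)OMe]2 (2.5 mol %), dppf (5.5 mol %), PhMe, 70 °C; then quinidine-derived 3,5-(CF3)2C6H3-thiourea (10 mol %), PhMe, −20 °C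
Reagents that add atoms: none
Why: Proposed new method: the Rh(I) aryloxide of 16 inserts into the formyl C–H bond to give a five-membered acyl–Rh(III) hydride chelate, syn-hydrometalation of the terminal alkyne of 19 places Rh on the unsubstituted carbon and C–C reductive elimination forms the C3–C4 bond of (E)-chalcone 20, after which the quinuclidine of the bifunctional catalyst deprotonates the one free phenol while its thiourea binds the enone carbonyl and the phenoxide adds to C2 to form the O1–C2 bond. The closest known reaction types are the Rh/diphosphine hydroacylation of alkynes with salicylaldehydes, its tandem use with oxa-Michael closure to chroman-4-ones, and the cinchona-thiourea closure of 2′-hydroxychalcones that carry an activating 3-alkoxycarbonyl group; new here is the relay of the two catalysts in one flask and the catalyst-controlled closure of a chalcone without that ester, reasoned to be feasible because the 6′-silyloxy group twists the ketone out of conjugation with the electron-rich ring and so raises enone electrophilicity and the rate of closure. Ring C closes in the 6-endo-trig oxa-Michael mode. The C2 stereocentre is set by the catalyst (face selection inside the ammonium phenoxide/thiourea–enone ion pair), and since the side-chain stereocentre is five bonds away no matched or mismatched case is expected. The step needs linear acyl delivery, which the terminal alkyne and its bulky ortho-silyloxyaryl group should secure, inertness of the two 1,1-disubstituted alkenes, which should not insert into the chelated acyl rhodium hydride, and closure through O1 only, which is guaranteed because O5 and O7 are silylated so the 6-substituted isomer cannot form. Racemic background closure must stay slow, for which the first stage is run without added base and the second at low temperature.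

Step 14
Reactants: 21 (2S)-2-(2,4-bis{[tert-butyl(dimethyl)silyl]oxy}phenyl)-8-[(2R)-5-methyl-2-(prop-1-en-2-yl)hex-5-en-1-yl]-5,7-bis{[tri(propan-2-yl)silyl]oxy}-2,3-dihydro-4H-chromen-4-one
Product: 22 remangiflavanone B, (2S)-2-(2,4-dihydroxyphenyl)-5,7-dihydroxy-8-[(2R)-5-methyl-2-(prop-1-en-2-yl)hex-5-en-1-yl]-2,3-dihydro-4H-chromen-4-one
Conditions: TBAF/AcOH (1:1), THF, 0 °C
Reagents that add atoms: none
Why: Buffered fluoride cleaves all four aryl silyl ethers without the base that would open the flavanone by retro-oxa-Michael reaction and without the acid that could cyclise the 7-OH onto the side-chain alkene, so C2 should be retained.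

**Compound list**

1 | (4R)-limonene 1,2-oxide, (+)-limonene oxide, cis/trans mixture | CC12OC1C[C@@H](CC2)C(C)=C | starting material
2 | (4R)-1-methyl-4-(prop-1-en-2-yl)cyclohexane-1,2-diol | CC1(O)C(O)C[C@@H](CC1)C(C)=C | intermediate
3 | (3R)-6-oxo-3-(prop-1-en-2-yl)heptanal | O=CC[C@@H](CCC(C)=O)C(C)=C | intermediate
4 | (3R)-6-oxo-3-(prop-1-en-2-yl)heptanoic acid | OC(=O)C[C@@H](CCC(C)=O)C(C)=C | intermediate
5 | (3R)-6-methyl-3-(prop-1-en-2-yl)hept-6-enoic acid | OC(=O)C[C@@H](CCC(C)=C)C(C)=C | intermediate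
6 | 2-thioxopyridin-1(2H)-yl (3R)-6-methyl-3-(prop-1-en-2-yl)hept-6-enoate (Barton ester) | S=C1C=CC=CN1OC(=O)C[C@@H](CCC(C)=C)C(C)=C | intermediate
7 | (3S)-3-(iodomethyl)-2,6-dimethylhepta-1,6-diene | IC[C@@H](CCC(C)=C)C(C)=C | intermediate
8 | phloroglucinol (benzene-1,3,5-triol) | Oc1cc(O)cc(O)c1 | starting material
9 | 3,5-bis(methoxymethoxy)phenol | COCOc1cc(O)cc(OCOC)c1 | intermediate
10 | [3,5-bis(methoxymethoxy)phenoxy]tri(propan-2-yl)silane | COCOc1cc(OCOC)cc(O[Si](C(C)C)(C(C)C)C(C)C)c1 | intermediate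
11 | {2,6-bis(methoxymethoxy)-4-{[tri(propan-2-yl)silyl]oxy}phenyl}lithium | [Li]c1c(OCOC)cc(O[Si](C(C)C)(C(C)C)C(C)C)cc1OCOC | intermediate
12 | {3,5-bis(methoxymethoxy)-4-[(2R)-5-methyl-2-(prop-1-en-2-yl)hex-5-en-1-yl]phenoxy}tri(propan-2-yl)silane | COCOc1cc(O[Si](C(C)C)(C(C)C)C(C)C)cc(OCOC)c1C[C@@H](CCC(C)=C)C(C)=C | intermediate
13 | 2-[(2R)-5-methyl-2-(prop-1-en-2-yl)hex-5-en-1-yl]-5-{[tri(propan-2-yl)silyl]oxy}benzene-1,3-diol | Oc1cc(O[Si](C(C)C)(C(C)C)C(C)C)cc(O)c1C[C@@H](CCC(C)=C)C(C)=C | intermediate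
14 | 4-(hydroxymethyl)-2-[(2R)-5-methyl-2-(prop-1-en-2-yl)hex-5-en-1-yl]-5-{[tri(propan-2-yl)silyl]oxy}benzene-1,3-diol | OCc1c(O)c(C[C@@H](CCC(C)=C)C(C)=C)c(O)cc1O[Si](C(C)C)(C(C)C)C(C)C | intermediate
15 | 2,4-dihydroxy-3-[(2R)-5-methyl-2-(prop-1-en-2-yl)hex-5-en-1-yl]-6-{[tri(propan-2-yl)silyl]oxy}benzaldehyde | O=Cc1c(O)c(C[C@@H](CCC(C)=C)C(C)=C)c(O)cc1O[Si](C(C)C)(C(C)C)C(C)C | intermediate
16 | 2-hydroxy-3-[(2R)-5-methyl-2-(prop-1-en-2-yl)hex-5-en-1-yl]-4,6-bis{[tri(propan-2-yl)silyl]oxy}benzaldehyde | O=Cc1c(O)c(C[C@@H](CCC(C)=C)C(C)=C)c(O[Si](C(C)C)(C(C)C)C(C)C)cc1O[Si](C(C)C)(C(C)C)C(C)C | intermediate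
17 | 2,4-dihydroxybenzaldehyde | O=Cc1ccc(O)cc1O | starting material
18 | 2,4-bis{[tert-butyl(dimethyl)silyl]oxy}benzaldehyde | O=Cc1ccc(O[Si](C)(C)C(C)(C)C)cc1O[Si](C)(C)C(C)(C)C | intermediate
19 | [(4-ethynyl-1,3-phenylene)bis(oxy)]bis[tert-butyl(dimethyl)silane] | C#Cc1ccc(O[Si](C)(C)C(C)(C)C)cc1O[Si](C)(C)C(C)(C)C | intermediate
20 | (2E)-3-(2,4-bis{[tert-butyl(dimethyl)silyl]oxy}phenyl)-1-{2-hydroxy-3-[(2R)-5-methyl-2-(prop-1-en-2-yl)hex-5-en-1-yl]-4,6-bis{[tri(propan-2-yl)silyl]oxy}phenyl}prop-2-en-1-one | O=C(/C=C/c1ccc(O[Si](C)(C)C(C)(C)C)cc1O[Si](C)(C)C(C)(C)C)c1c(O)c(C[C@@H](CCC(C)=C)C(C)=C)c(O[Si](C(C)C)(C(C)C)C(C)C)cc1O[Si](C(C)C)(C(C)C)C(C)C | intermediate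
21 | (2S)-2-(2,4-bis{[tert-butyl(dimethyl)silyl]oxy}phenyl)-8-[(2R)-5-methyl-2-(prop-1-en-2-yl)hex-5-en-1-yl]-5,7-bis{[tri(propan-2-yl)silyl]oxy}-2,3-dihydro-4H-chromen-4-one | C=C(C)CC[C@H](Cc1c(O[Si](C(C)C)(C(C)C)C(C)C)cc(O[Si](C(C)C)(C(C)C)C(C)C)c2c1O[C@H](c1ccc(O[Si](C)(C)C(C)(C)C)cc1O[Si](C)(C)C(C)(C)C)CC2=O)C(=C)C | intermediate
22 | remangiflavanone B, (2S)-2-(2,4-dihydroxyphenyl)-5,7-dihydroxy-8-[(2R)-5-methyl-2-(prop-1-en-2-yl)hex-5-en-1-yl]-2,3-dihydro-4H-chromen-4-one | C=C(C)CC[C@H](Cc1c(O)cc(O)c2c1O[C@H](c1ccc(O)cc1O)CC2=O)C(=C)C | target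

**Step count and risks**

Total steps: 14. Longest linear sequence: 10 (steps 1, 2, 3, 4, 7, 8, 9, 10, 13, 14).

1. Step 13 (bears the label). Two things may go wrong. The chalcone may close under the rhodium aryloxide before the chiral catalyst is present, or the organocatalyst may discriminate the enone faces poorly without a 3-acyl handle; either gives a mixture of C2 epimers. Markovnikov acyl delivery to the alkyne is also possible. The fallback uses known chemistry, sets out from 16 and 18 and comes back at 21. Roskamp homologation of 16 with allyl diazoacetate (SnCl2 cat.) should give allyl 3-{2-hydroxy-3-[(2R)-5-methyl-2-(prop-1-en-2-yl)hex-5-en-1-yl]-4,6-bis{[tri(propan-2-yl)silyl]oxy}phenyl}-3-oxopropanoate F1. Knoevenagel condensation of F1 with 18 (piperidinium acetate, benzene) should give the alkylidene β-keto ester F2, the activated substrate class for which cinchona-thiourea oxa-Michael closure is established. That closure should give the allyl (2S)-4-oxochromane-3-carboxylate F3, and Pd(PPh3)4/morpholine deallylation–decarboxylation returns 21.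

2. Step 7. The aryllithium may act as a base and eliminate HI from 7 (the β-hydrogen is tertiary and allylic), or iodine–lithium exchange may compete with substitution. The fallback reverses the polarity, sets out from 10 and 7 and comes back at 12. Lithiation of 10 and an iodine quench should give {4-iodo-3,5-bis(methoxymethoxy)phenoxy}tri(propan-2-yl)silane F4. Zinc insertion into 7 (Zn dust, LiCl, THF) should give iodo[(2S)-5-methyl-2-(prop-1-en-2-yl)hex-5-en-1-yl]zinc F5. Negishi coupling of F4 with F5 (Pd(OAc)2, SPhos) gives 12.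

3. Step 4. The primary radical may cyclise onto the 1,1-disubstituted alkene, or iodoform-derived radicals may add to the alkenes, in competition with iodine transfer. The fallback is a polar one-carbon degradation, sets out from 5 and comes back at 7. Hydroxylation of the dianion of 5 (LDA, then O2/P(OEt)3) should give (3S)-2-hydroxy-6-methyl-3-(prop-1-en-2-yl)hept-6-enoic acid F6 (epimers at C2). Oxidative decarboxylation with Pb(OAc)4 should give the configurationally labile (2S)-5-methyl-2-(prop-1-en-2-yl)hex-5-enal F7, which is reduced in the same flask with NaBH4 to (2S)-5-methyl-2-(prop-1-en-2-yl)hex-5-en-1-ol F8. Appel iodination (I2, PPh3, imidazole) gives 7.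

Further compounds
F1 | step 13 | allyl 3-{2-hydroxy-3-[(2R)-5-methyl-2-(prop-1-en-2-yl)hex-5-en-1-yl]-4,6-bis{[tri(propan-2-yl)silyl]oxy}phenyl}-3-oxopropanoate | C=CCOC(=O)CC(=O)c1c(O)c(C[C@@H](CCC(C)=C)C(C)=C)c(O[Si](C(C)C)(C(C)C)C(C)C)cc1O[Si](C(C)C)(C(C)C)C(C)C
F2 | step 13 | allyl 3-(2,4-bis{[tert-butyl(dimethyl)silyl]oxy}phenyl)-2-{2-hydroxy-3-[(2R)-5-methyl-2-(prop-1-en-2-yl)hex-5-en-1-yl]-4,6-bis{[tri(propan-2-yl)silyl]oxy}benzoyl}prop-2-enoate | C=CCOC(=O)C(=Cc1ccc(O[Si](C)(C)C(C)(C)C)cc1O[Si](C)(C)C(C)(C)C)C(=O)c1c(O)c(C[C@@H](CCC(C)=C)C(C)=C)c(O[Si](C(C)C)(C(C)C)C(C)C)cc1O[Si](C(C)C)(C(C)C)C(C)C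
F3 | step 13 | allyl (2S)-2-(2,4-bis{[tert-butyl(dimethyl)silyl]oxy}phenyl)-8-[(2R)-5-methyl-2-(prop-1-en-2-yl)hex-5-en-1-yl]-4-oxo-5,7-bis{[tri(propan-2-yl)silyl]oxy}chromane-3-carboxylate | C=CCOC(=O)C1C(=O)c2c(O[Si](C(C)C)(C(C)C)C(C)C)cc(O[Si](C(C)C)(C(C)C)C(C)C)c(C[C@@H](CCC(C)=C)C(C)=C)c2O[C@@H]1c1ccc(O[Si](C)(C)C(C)(C)C)cc1O[Si](C)(C)C(C)(C)C
F4 | step 7 | {4-iodo-3,5-bis(methoxymethoxy)phenoxy}tri(propan-2-yl)silane | COCOc1cc(O[Si](C(C)C)(C(C)C)C(C)C)cc(OCOC)c1I
F5 | step 7 | iodo[(2S)-5-methyl-2-(prop-1-en-2-yl)hex-5-en-1-yl]zinc | I[Zn]C[C@@H](CCC(C)=C)C(C)=C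
F6 | step 4 | (3S)-2-hydroxy-6-methyl-3-(prop-1-en-2-yl)hept-6-enoic acid | OC(=O)C(O)[C@@H](CCC(C)=C)C(C)=C
F7 | step 4 | (2S)-5-methyl-2-(prop-1-en-2-yl)hex-5-enal | O=C[C@@H](CCC(C)=C)C(C)=C
F8 | step 4 | (2S)-5-methyl-2-(prop-1-en-2-yl)hex-5-en-1-ol | OC[C@@H](CCC(C)=C)C(C)=C
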